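## Structural features

The target is a furofuran lignan: two oxolane rings, ring A (C1–C2–O3–C4–C5) and ring B (C1–C5–C6–O7–C8), cis-fused through the C1–C5 bond into a 3,7-dioxabicyclo[3.3.0]octane. C2 carries a 4-hydroxy-3-methoxyphenyl (guaiacyl) group, C6 a 3,4-dimethoxyphenyl (veratryl) group and the bridgehead C1 a tertiary acetate, so the two halves are not equivalent and each aryl group has to be brought in separately. Four stereocentres stand in a row, C2–C1–C5–C6, with the configuration (1S,2R,5R,6S): both aryl groups lie on the convex face, the C2 aryl cis to the C1 oxygen and the C6 aryl cis to H5 (trans to the C4 arm). Fragile points are the two benzylic C–O bonds on electron-rich rings (they ionise under acid and are open to hydrogenolysis), the tertiary acetate next to benzylic C2, and the free phenol. The real difficulty is C1, a fully substituted C–O centre whose configuration must be fixed against C2 on one side and C5/C6 on the other without ever making a benzylic cation. The feature used is that C1 carries an oxygen and, next to it, the C8 methylene bound to O7. This is the pattern left when the C6 oxygen opens a terminal C1–C8 epoxide at C8. That epoxide is the Payne isomer of the C1–C2 epoxide of an (E)-allylic alcohol with its hydroxyl on C8, which reagent-controlled epoxidation can deliver in either absolute sense.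

## Logic of the disconnections

**22 back to 21 and 20.** The phenolic O–benzyl bond and then the O–acetyl bond at C1 are cut. The phenol stays masked to the end because it would otherwise be sulfonylated and acetylated; the acetate is put on late because it would not survive alkoxide or fluoride steps. The gain is the neutral, base-stable bicyclic alcohol 20. The forward steps need an acylation that reaches a hindered bridgehead hydroxyl and a hydrogenolysis that stops at the aryl benzyl ether.

**20 back to 18.** The O3–C4 bond is cut, which opens ring A to a triol. Cutting here and not at C2–O3 makes the C2 oxygen the nucleophile, so benzylic C2 keeps its configuration. The gain is a monocyclic oxolane whose three hydroxyls differ in class (primary, secondary benzylic, tertiary). The forward step must activate only the primary C4 hydroxyl (transient sulfonate 19) and close 5-exo-tet.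

**18 back to 17.** The O–Si bond at C4 is cut. The C4 oxygen has to be blocked during the cascade or it competes with O6 for C8. A tri-isopropylsilyl ether is chosen over a smaller silyl ether because a 1,3 O-to-O silyl shift to the C6 alkoxide would free exactly that competitor. The demand is a fluoride deprotection that leaves the benzylic alcohol alone.

**17 back to 15 (key step).** The O7–C8 bond and the tertiary C1–O bond are cut, passing through 16. This removes ring B and returns the C1 oxygen to C8 as a primary hydroxyl, so that C1 and C2 become the two carbons of one epoxide. The gain is an acyclic epoxy alcohol with stereocentres that can be set in the open chain. The forward step needs base and no acid, the C6 oxygen as the only free nucleophile besides O8, and a 5-exo choice of C8 over benzylic C2.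

**15 back to 14 and 13.** The C6 hydroxyl is re-masked as its triethylsilyl ether and the two epoxide C–O bonds are cut, which leaves the (E)-alkene. The epoxidation sets C1 and C2 under reagent control before any ring exists. O6 stays silylated while tetravalent titanium is present, because a free hydroxyl three atoms from an electron-rich benzylic epoxide could bind the catalyst and open the epoxide at C2. The (1R,2R) epoxide belongs to the series opposite to the (2S,3S) epoxide that L-(+)-tartrate gives from (E)-cinnamyl alcohol, so the D-(−)-tartrate is required. The alkene must be (E), and one silyl ether (secondary, triethyl) must afterwards be cleaved beside another (primary, tri-isopropyl).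

**13 back to 12, 11 and 10.** No skeletal bond is cut: C8 returns to the ester level, the C4 silyl ether to the alcohol and that alcohol to the acyl oxazolidinone. Each oxygen gets its own moment: O6 is silylated first, O4 appears when the auxiliary is removed and is silylated while C8 is still an ester, and C8 is reduced last. A tert-butyl ester is used at C8 so that neither O4 nor O6 can lactonise onto it and so that borohydride separates imide from ester cleanly. The demand is hydride chemoselectivity.

**10 and 9 back to 6 and 7.** The C5–C6 bond is cut (aldol transform). This splits the molecule into its two aryl halves and makes 7 a commodity aldehyde. The relationship needed is syn in aldol terms: C1 and the hydroxyl lie on the same side of the C4–C5–C6–aryl zigzag. It reads as anti only if the chain is drawn through C1 and the C4 arm is counted as the substituent. An anti-selective aldol would put the ring B aryl group cis to the C4 arm. The sense required (C5 S, C6 S in 9) is that of the boron enolate of the (S)-benzyl oxazolidinone.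

**6 back to 3 and 4, and 3 back to 1 and 2.** The N–acyl bond and then the C1=C2 double bond are cut (Stobbe transform). The gain is three commercial compounds (1, 2, 7) and the recoverable 4. The forward step must give the (E)-alkene (aryl cis to C5), which is what makes the later epoxide trans, and must leave the acid on C4 and the ester on C8.

## Other disconnections considered

**Alternative 1:** The cut is C1–C5 together with C2–O3. The forward step starts from the epoxy enol acetate A1, in which O7 links C6 to the C8 methylene of a 2-acetoxy-3-arylallyl group. Cp2TiCl (trivalent titanium) would open the C4–C5 epoxide homolytically to a C5 radical, which adds 5-exo-trig to C1 of the enol acetate. Iodine would then make the benzylic C2 centre electrophilic and the C4 oxygen would capture it, giving A2, the silyl ether of the target.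
- In its favour: two rings, one C–C bond, one C–O bond and three stereocentres (C1, C5, C2) come from a substrate with one controlling stereocentre, and the acetate is already in place. Titanocene cyclisations of epoxy cinnamyl ethers to furofurans are a close relative.
- Against it here: the radical must add to the acetoxy-bearing carbon and create a quaternary centre. The C2 radical is β to the acetate, so reduction to a benzylic titanium species would invite β-elimination of acetate, and a 1,2-acyloxy shift is also possible.
- Comparison on structure: the cis fusion and the exo aryl at C2 are served as well as in the chosen plan. C1 and C5 rest on substrate control from C6 alone.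
- Comparison on mechanism: one radical step sets C1, where the chosen plan uses a reagent-controlled epoxidation followed by a stereospecific inversion.
- Comparison on step economy: the alternative is clearly better.

**Alternative 2:** The cut is C1–C2 and C4–C5, a [3+2] retron across ring A. CsF would desilylate the α-chloro ether A3 (made from 1) to the non-stabilised carbonyl ylide A4, which adds across the C1=C5 bond of the acetoxy butenolide A5 to give the lactone A6.
- In its favour: it is convergent, and ring A, the C1 acetate and three stereocentres (C1, C2, C5) arrive in one step. Addition anti to the C6 aryl group of A5 should give the right C5/C6 relationship, the cis fusion is automatic, and the polarity match (nucleophilic CH2 terminus to C5) supports the needed regiochemistry.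
- Against it here: endo/exo selectivity at C2 is not secured. A5 is the enol acetate of an α-keto lactone and is open to acyl transfer by fluoride. A6 still has a carbonyl at C8, which must be taken down to CH2 beside a tertiary acetate and two acid-sensitive benzylic ethers.
- Comparison on structure: it is the equal of the chosen plan for C1 relative to C5/C6 and weaker at C2.
- Comparison on mechanism: a concerted cycloaddition is cleaner than a cascade, which is a point for the alternative.
- Comparison on step economy: the alternative is better up to A6, but the redox steps at C8 give the advantage back; in the chosen plan C8 has the right oxidation level from the epoxidation onward.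

**Alternative 3:** The cut is the C1–C2 carbon–carbon bond. Irradiation of the oxolan-3-one A7 (ring B with a C1 ketone and the CH2–O–CH2Ar chain on C5) would excite the ketone, whose oxygen abstracts the δ-hydrogen at C2 (benzylic and α to O3). The 1,5-biradical would recombine to form C1–C2, closing ring A and creating the C1 hydroxyl. The product A8 is identical with 20.
- In its favour: the quaternary carbinol and ring A are made without any activating group or reagent, the C2–H bond is among the weakest in the molecule, and A7 is reachable from the same aldol chemistry in fewer operations than 18.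
- Against it here: α-cleavage of the α-alkoxy ketone and β-scission of the biradical compete, the two electron-rich arenes absorb and can transfer an electron, and C5 of A7 is epimerisable. The configuration at C2 and the face of C1 that is attacked are decided in the biradical without a control element.
- Comparison on structure: equal, since the product is the same compound and the last two steps are shared.
- Comparison on mechanism: two stereocentres set in an excited-state step are less controllable than the ground-state SN2 steps of the chosen plan.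
- Comparison on step economy: equal or slightly better.

Key step: step 10

Remark: the locants C1–C8 of the bicyclic target are used for every intermediate; CIP descriptors in the names follow the systematic numbering of each name.
Assumption: 1 (the benzyl ether of vanillin) is bought as such; it is one O-alkylation away from vanillin.

## Route

Step 1
Reactants: 1 4-(benzyloxy)-3-methoxybenzaldehyde; 2 di-tert-butyl succinate
Product: 3 (3E)-4-[4-(benzyloxy)-3-methoxyphenyl]-3-(tert-butoxycarbonyl)but-3-enoic acid
Conditions: KOtBu, t-BuOH, 60 °C; then aq. HCl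
Reagents that add atoms: none
Why: Stobbe condensation: the succinate enolate adds to the aldehyde, the alkoxide lactonises onto the second ester and base-induced ring opening (E1cB) gives the half-ester with the acid on the CH2 arm (C4) and the ester on the alkene carbon (C8); the (E)-isomer (aryl trans to the ester, cis to C5) should predominate.

Step 2
Reactants: 3 (3E)-4-[4-(benzyloxy)-3-methoxyphenyl]-3-(tert-butoxycarbonyl)but-3-enoic acid; 4 (4S)-4-benzyl-1,3-oxazolidin-2-one
Product: 6 (4S)-4-benzyl-3-{(3E)-4-[4-(benzyloxy)-3-methoxyphenyl]-3-(tert-butoxycarbonyl)but-3-enoyl}-1,3-oxazolidin-2-one, via mixed pivalic anhydride 5 (not isolated)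
Conditions: t-BuCOCl, Et3N, THF, −20 °C; then 4, LiCl, −20 °C to rt
Reagents that add atoms: pivaloyl chloride, CC(C)(C)C(=O)Cl (its atoms appear only in 5)
Why: N-acylation of the oxazolidinone through the mixed anhydride with LiCl assistance; attack should occur at the less hindered carbonyl of 5, and no stereocentre is formed.

Step 3
Reactants: 6 (4S)-4-benzyl-3-{(3E)-4-[4-(benzyloxy)-3-methoxyphenyl]-3-(tert-butoxycarbonyl)but-3-enoyl}-1,3-oxazolidin-2-one; 7 3,4-dimethoxybenzaldehyde
Product: 9 tert-butyl (2E,3S,4S)-2-[4-(benzyloxy)-3-methoxybenzylidene]-3-{[(4S)-4-benzyl-2-oxo-1,3-oxazolidin-3-yl]carbonyl}-4-(3,4-dimethoxyphenyl)-4-hydroxybutanoate, via Z boron enolate 8 (not isolated)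
Conditions: Bu2BOTf, iPr2NEt, CH2Cl2, −78 to 0 °C; 7, −78 to 0 °C; pH 7 phosphate buffer, MeOH, 30% H2O2, 0 °C
Reagents that add atoms: dibutylboron triflate, CCCCB(CCCC)OS(=O)(=O)C(F)(F)F (its atoms appear only in 8)
Why: Evans syn aldol: the Z boron enolate should react through a chair Zimmerman–Traxler transition state with the auxiliary carbonyl turned away and the benzyl group shielding one face, which sets C5 (S) and C6 (S) together with C1 and the hydroxyl syn; the closed transition state directs attack to C5 and not to benzylic C2 of the dienolate, and the tert-butyl ester should not lactonise with the new hydroxyl.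

Step 4
Reactants: 9 tert-butyl (2E,3S,4S)-2-[4-(benzyloxy)-3-methoxybenzylidene]-3-{[(4S)-4-benzyl-2-oxo-1,3-oxazolidin-3-yl]carbonyl}-4-(3,4-dimethoxyphenyl)-4-hydroxybutanoate
Product: 10 tert-butyl (2E,3S,4S)-2-[4-(benzyloxy)-3-methoxybenzylidene]-3-{[(4S)-4-benzyl-2-oxo-1,3-oxazolidin-3-yl]carbonyl}-4-(3,4-dimethoxyphenyl)-4-[(triethylsilyl)oxy]butanoate
Conditions: Et3SiCl, imidazole, 4-(dimethylamino)pyridine (cat.), DMF, rt
Reagents that add atoms: chlorotriethylsilane, CC[Si](Cl)(CC)CC
Why: Silyl ether formation at the secondary benzylic hydroxyl; it blocks retro-aldol and keeps O6 inert through the hydride and titanium steps.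

Step 5
Reactants: 10 tert-butyl (2E,3S,4S)-2-[4-(benzyloxy)-3-methoxybenzylidene]-3-{[(4S)-4-benzyl-2-oxo-1,3-oxazolidin-3-yl]carbonyl}-4-(3,4-dimethoxyphenyl)-4-[(triethylsilyl)oxy]butanoate
Product: 11 tert-butyl (2E,3R,4S)-2-[4-(benzyloxy)-3-methoxybenzylidene]-4-(3,4-dimethoxyphenyl)-3-(hydroxymethyl)-4-[(triethylsilyl)oxy]butanoate
Conditions: LiBH4, MeOH (1 equiv), THF, 0 °C; aq. NH4Cl
Reagents that add atoms: none
Why: Reductive cleavage of the N-acyl oxazolidinone; the imide carbonyl is far more electrophilic than the hindered, conjugated tert-butyl ester, which should stay, and the auxiliary is recovered (the descriptor at C5 changes from S to R by priority only).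

Step 6
Reactants: 11 tert-butyl (2E,3R,4S)-2-[4-(benzyloxy)-3-methoxybenzylidene]-4-(3,4-dimethoxyphenyl)-3-(hydroxymethyl)-4-[(triethylsilyl)oxy]butanoate
Product: 12 tert-butyl (2E,3R,4S)-2-[4-(benzyloxy)-3-methoxybenzylidene]-4-(3,4-dimethoxyphenyl)-4-[(triethylsilyl)oxy]-3-{[(triisopropylsilyl)oxy]methyl}butanoate
Conditions: iPr3SiCl, imidazole, 4-(dimethylamino)pyridine (cat.), DMF, rt
Reagents that add atoms: chlorotriisopropylsilane, CC(C)[Si](Cl)(C(C)C)C(C)C
Why: Silyl ether formation at the only free hydroxyl; the tri-isopropylsilyl group is chosen because it should not migrate to a neighbouring alkoxide in step 10.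

Step 7
Reactants: 12 tert-butyl (2E,3R,4S)-2-[4-(benzyloxy)-3-methoxybenzylidene]-4-(3,4-dimethoxyphenyl)-4-[(triethylsilyl)oxy]-3-{[(triisopropylsilyl)oxy]methyl}butanoate
Product: 13 (2E,3R,4S)-2-[4-(benzyloxy)-3-methoxybenzylidene]-4-(3,4-dimethoxyphenyl)-4-[(triethylsilyl)oxy]-3-{[(triisopropylsilyl)oxy]methyl}butan-1-ol
Conditions: iBu2AlH, CH2Cl2, −78 to 0 °C; aq. potassium sodium tartrate
Reagents that add atoms: none
Why: 1,2-Reduction of the α,β-unsaturated ester to the allylic alcohol by the aluminium hydride; the alkene geometry and the silyl and benzyl ethers should be unaffected.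

Step 8
Reactants: 13 (2E,3R,4S)-2-[4-(benzyloxy)-3-methoxybenzylidene]-4-(3,4-dimethoxyphenyl)-4-[(triethylsilyl)oxy]-3-{[(triisopropylsilyl)oxy]methyl}butan-1-ol
Product: 14 [(2R,3R)-3-[4-(benzyloxy)-3-methoxyphenyl]-2-{(1S,2R)-1-(3,4-dimethoxyphenyl)-1-[(triethylsilyl)oxy]-3-[(triisopropylsilyl)oxy]propan-2-yl}oxiran-2-yl]methanol
Conditions: Ti(OiPr)4 (0.2 equiv), D-(−)-diisopropyl tartrate (0.25 equiv), t-BuOOH in decane, 4 Å molecular sieves, CH2Cl2, −25 °C
Reagents that add atoms: tert-butyl hydroperoxide, CC(C)(C)OO
Why: Sharpless asymmetric epoxidation: the allylic alkoxide binds the titanium tartrate and oxygen is delivered to one alkene face under reagent control; D-(−)-tartrate is the ligand of the (2R,3R) series (L-(+)-tartrate gives the (2S,3S) epoxide from (E)-cinnamyl alcohol), so C1 (R) and C2 (R) should result, and substoichiometric titanium, sieves and low temperature limit opening of the electron-rich benzylic epoxide.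

Step 9
Reactants: 14 [(2R,3R)-3-[4-(benzyloxy)-3-methoxyphenyl]-2-{(1S,2R)-1-(3,4-dimethoxyphenyl)-1-[(triethylsilyl)oxy]-3-[(triisopropylsilyl)oxy]propan-2-yl}oxiran-2-yl]methanol
Product: 15 [(2R,3R)-3-[4-(benzyloxy)-3-methoxyphenyl]-2-{(1S,2R)-1-(3,4-dimethoxyphenyl)-1-hydroxy-3-[(triisopropylsilyl)oxy]propan-2-yl}oxiran-2-yl]methanol
Conditions: Bu4NF, AcOH (1:1), THF, 0 °C
Reagents that add atoms: none
Why: Fluoride cleavage of the triethylsilyl ether, which is much more labile than the primary tri-isopropylsilyl ether; the acetic acid buffer keeps the medium too weakly basic to start the cascade and too weakly acidic to open the epoxide.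

Step 10
Reactants: 15 [(2R,3R)-3-[4-(benzyloxy)-3-methoxyphenyl]-2-{(1S,2R)-1-(3,4-dimethoxyphenyl)-1-hydroxy-3-[(triisopropylsilyl)oxy]propan-2-yl}oxiran-2-yl]methanol
Product: 17 (3S,4R,5S)-3-{(R)-[4-(benzyloxy)-3-methoxyphenyl](hydroxy)methyl}-5-(3,4-dimethoxyphenyl)-4-{[(triisopropylsilyl)oxy]methyl}oxolan-3-ol, via Payne-isomeric terminal epoxide 16 (not isolated)
Conditions: KOtBu (2.2 equiv), t-BuOH–THF, 0 °C to rt; aq. NH4Cl
Reagents that add atoms: none
Why: The potassium alkoxide on C8 attacks C1 from the rear of the C1–O epoxide bond (3-exo-tet), which gives the terminal C1–C8 epoxide 16 with a C2 alkoxide, C1 being inverted and C2 untouched. The two epoxy alkoxides interconvert; 16 is the minor but more electrophilic partner, and the C6 alkoxide opens it at its unsubstituted carbon C8, an irreversible 5-exo-tet closure of ring B that leaves the tertiary C1 alkoxide and drains the equilibrium. The closest known reaction type is the Payne rearrangement of a 2,3-epoxy alcohol with capture of the 1,2-epoxide at its terminal carbon by a nucleophile present in the flask, here an internal alkoxide. The only stereocentre that changes is C1: its oxygen face was chosen by the reagent-controlled epoxidation of step 8 and is inverted stereospecifically, so C1 becomes S with the C2 arm cis to the C4 arm on ring B, while C2, C5 and C6 are carried through. The step needs attack of O6 at C8 of 16 and not at benzylic C2 of 15 (5-endo) or at C1 (4-exo): base keeps both epoxides from ionising, C2 is flanked by the quaternary C1, and a primary epoxide carbon reached through a five-membered transition state should be by far the fastest site. It also needs O6 and not O4 as the ring-closing oxygen, which the tri-isopropylsilyl ether secures because it should not migrate to the neighbouring alkoxide; t-BuOH serves as proton shuttle for the alkoxide exchanges.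

Step 11
Reactants: 17 (3S,4R,5S)-3-{(R)-[4-(benzyloxy)-3-methoxyphenyl](hydroxy)methyl}-5-(3,4-dimethoxyphenyl)-4-{[(triisopropylsilyl)oxy]methyl}oxolan-3-ol
Product: 18 (3S,4R,5S)-3-{(R)-[4-(benzyloxy)-3-methoxyphenyl](hydroxy)methyl}-5-(3,4-dimethoxyphenyl)-4-(hydroxymethyl)oxolan-3-ol
Conditions: Bu4NF, THF, rt; aq. NH4Cl
Reagents that add atoms: none
Why: Fluoride cleavage of the primary silyl ether; no other group should react and no stereocentre is touched.

Step 12
Reactants: 18 (3S,4R,5S)-3-{(R)-[4-(benzyloxy)-3-methoxyphenyl](hydroxy)methyl}-5-(3,4-dimethoxyphenyl)-4-(hydroxymethyl)oxolan-3-ol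
Product: 20 (1S,2R,5R,6S)-2-[4-(benzyloxy)-3-methoxyphenyl]-6-(3,4-dimethoxyphenyl)-3,7-dioxabicyclo[3.3.0]octan-1-ol, via primary tosylate 19 (not isolated)
Conditions: TsCl (1.1 equiv), Et3N, 4-(dimethylamino)pyridine (cat.), CH2Cl2, 0 °C; then K2CO3, MeOH, rt
Reagents that add atoms: 4-methylbenzenesulfonyl chloride, Cc1ccc(cc1)S(Cl)(=O)=O (its atoms appear only in 19)
Why: Selective sulfonylation of the primary hydroxyl (far more reactive than the secondary benzylic and the tertiary one), then Williamson-type 5-exo-tet closure of ring A by the C2 oxygen; C2–O is the nucleophile, so C2 keeps its configuration, the cis fusion follows from C2 and C4 being cis on ring B, and the mild carbonate keeps alkoxide concentration low, which disfavours fragmentation through the C1 alkoxide.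

Step 13
Reactants: 20 (1S,2R,5R,6S)-2-[4-(benzyloxy)-3-methoxyphenyl]-6-(3,4-dimethoxyphenyl)-3,7-dioxabicyclo[3.3.0]octan-1-ol
Product: 21 (1S,2R,5R,6S)-2-[4-(benzyloxy)-3-methoxyphenyl]-6-(3,4-dimethoxyphenyl)-3,7-dioxabicyclo[3.3.0]octan-1-yl acetate
Conditions: Ac2O, Et3N, 4-(dimethylamino)pyridine, CH2Cl2, rt to 40 °C
Reagents that add atoms: acetic anhydride, CC(=O)OC(C)=O
Why: Acyl-pyridinium (nucleophilic catalysis) acetylation of the tertiary bridgehead hydroxyl, which points to the convex face; no other hydroxyl is left to compete.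

Step 14
Reactants: 21 (1S,2R,5R,6S)-2-[4-(benzyloxy)-3-methoxyphenyl]-6-(3,4-dimethoxyphenyl)-3,7-dioxabicyclo[3.3.0]octan-1-yl acetate
Product: 22 (1S,2R,5R,6S)-6-(3,4-dimethoxyphenyl)-2-(4-hydroxy-3-methoxyphenyl)-3,7-dioxabicyclo[3.3.0]octan-1-yl acetate
Conditions: H2 (1 atm), 10% Pd/C, EtOAc, rt
Reagents that add atoms: none
Why: Hydrogenolysis of the aryl benzyl ether in a neutral solvent; aryl O–benzyl bonds should cleave much faster than the benzylic ring ethers, so the reaction is stopped after one equivalent of hydrogen.

## Compound list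

1 | 4-(benzyloxy)-3-methoxybenzaldehyde (O-benzylvanillin) | COc1cc(C=O)ccc1OCc1ccccc1 | starting material
2 | di-tert-butyl butanedioate (di-tert-butyl succinate) | CC(C)(C)OC(=O)CCC(=O)OC(C)(C)C | starting material
3 | (3E)-4-[4-(benzyloxy)-3-methoxyphenyl]-3-(tert-butoxycarbonyl)but-3-enoic acid | COc1cc(/C=C(\CC(=O)O)C(=O)OC(C)(C)C)ccc1OCc1ccccc1 | intermediate
4 | (4S)-4-benzyl-1,3-oxazolidin-2-one | O=C1N[C@@H](Cc2ccccc2)CO1 | starting material
5 | mixed anhydride of 3 with pivalic acid | COc1cc(/C=C(\CC(=O)OC(=O)C(C)(C)C)C(=O)OC(C)(C)C)ccc1OCc1ccccc1 | intermediate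
6 | (4S)-4-benzyl-3-{(3E)-4-[4-(benzyloxy)-3-methoxyphenyl]-3-(tert-butoxycarbonyl)but-3-enoyl}-1,3-oxazolidin-2-one | COc1cc(/C=C(\CC(=O)N2[C@@H](Cc3ccccc3)COC2=O)C(=O)OC(C)(C)C)ccc1OCc1ccccc1 | intermediate
7 | 3,4-dimethoxybenzaldehyde (veratraldehyde) | COc1ccc(C=O)cc1OC | starting material
8 | (Z)-O-dibutylboron enolate of 6 (C4=C5 double bond, boron on the acyl oxygen, oxygen and C1 cis) | CCCCB(CCCC)O/C(N1[C@@H](Cc2ccccc2)COC1=O)=C\C(C(=O)OC(C)(C)C)=C/c1ccc(OCc2ccccc2)c(OC)c1 | intermediate
9 | tert-butyl (2E,3S,4S)-2-[4-(benzyloxy)-3-methoxybenzylidene]-3-{[(4S)-4-benzyl-2-oxo-1,3-oxazolidin-3-yl]carbonyl}-4-(3,4-dimethoxyphenyl)-4-hydroxybutanoate | O=C(N1[C@@H](Cc2ccccc2)COC1=O)[C@@H](/C(C(=O)OC(C)(C)C)=C\c1ccc(OCc2ccccc2)c(OC)c1)[C@H](O)c1ccc(OC)c(OC)c1 | intermediate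
10 | tert-butyl (2E,3S,4S)-2-[4-(benzyloxy)-3-methoxybenzylidene]-3-{[(4S)-4-benzyl-2-oxo-1,3-oxazolidin-3-yl]carbonyl}-4-(3,4-dimethoxyphenyl)-4-[(triethylsilyl)oxy]butanoate | O=C(N1[C@@H](Cc2ccccc2)COC1=O)[C@@H](/C(C(=O)OC(C)(C)C)=C\c1ccc(OCc2ccccc2)c(OC)c1)[C@H](O[Si](CC)(CC)CC)c1ccc(OC)c(OC)c1 | intermediate
11 | tert-butyl (2E,3R,4S)-2-[4-(benzyloxy)-3-methoxybenzylidene]-4-(3,4-dimethoxyphenyl)-3-(hydroxymethyl)-4-[(triethylsilyl)oxy]butanoate | OC[C@@H](/C(C(=O)OC(C)(C)C)=C\c1ccc(OCc2ccccc2)c(OC)c1)[C@H](O[Si](CC)(CC)CC)c1ccc(OC)c(OC)c1 | intermediate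
12 | tert-butyl (2E,3R,4S)-2-[4-(benzyloxy)-3-methoxybenzylidene]-4-(3,4-dimethoxyphenyl)-4-[(triethylsilyl)oxy]-3-{[(triisopropylsilyl)oxy]methyl}butanoate | CC(C)[Si](OC[C@@H](/C(C(=O)OC(C)(C)C)=C\c1ccc(OCc2ccccc2)c(OC)c1)[C@H](O[Si](CC)(CC)CC)c1ccc(OC)c(OC)c1)(C(C)C)C(C)C | intermediate
13 | (2E,3R,4S)-2-[4-(benzyloxy)-3-methoxybenzylidene]-4-(3,4-dimethoxyphenyl)-4-[(triethylsilyl)oxy]-3-{[(triisopropylsilyl)oxy]methyl}butan-1-ol | CC(C)[Si](OC[C@@H](/C(CO)=C\c1ccc(OCc2ccccc2)c(OC)c1)[C@H](O[Si](CC)(CC)CC)c1ccc(OC)c(OC)c1)(C(C)C)C(C)C | intermediate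
14 | [(2R,3R)-3-[4-(benzyloxy)-3-methoxyphenyl]-2-{(1S,2R)-1-(3,4-dimethoxyphenyl)-1-[(triethylsilyl)oxy]-3-[(triisopropylsilyl)oxy]propan-2-yl}oxiran-2-yl]methanol | COc1cc([C@H]2O[C@@]2(CO)[C@H](CO[Si](C(C)C)(C(C)C)C(C)C)[C@H](O[Si](CC)(CC)CC)c3ccc(OC)c(OC)c3)ccc1OCc1ccccc1 | intermediate
15 | [(2R,3R)-3-[4-(benzyloxy)-3-methoxyphenyl]-2-{(1S,2R)-1-(3,4-dimethoxyphenyl)-1-hydroxy-3-[(triisopropylsilyl)oxy]propan-2-yl}oxiran-2-yl]methanol | COc1cc([C@H]2O[C@@]2(CO)[C@H](CO[Si](C(C)C)(C(C)C)C(C)C)[C@H](O)c3ccc(OC)c(OC)c3)ccc1OCc1ccccc1 | intermediate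
16 | (R)-[4-(benzyloxy)-3-methoxyphenyl]{(2S)-2-[(1S,2R)-1-(3,4-dimethoxyphenyl)-1-hydroxy-3-[(triisopropylsilyl)oxy]propan-2-yl]oxiran-2-yl}methanol | COc1cc([C@@H](O)[C@@]2(CO2)[C@H](CO[Si](C(C)C)(C(C)C)C(C)C)[C@H](O)c3ccc(OC)c(OC)c3)ccc1OCc1ccccc1 | intermediate
17 | (3S,4R,5S)-3-{(R)-[4-(benzyloxy)-3-methoxyphenyl](hydroxy)methyl}-5-(3,4-dimethoxyphenyl)-4-{[(triisopropylsilyl)oxy]methyl}oxolan-3-ol | COc1cc([C@@H](O)[C@@]2(O)CO[C@H](c3ccc(OC)c(OC)c3)[C@H]2CO[Si](C(C)C)(C(C)C)C(C)C)ccc1OCc1ccccc1 | intermediate
18 | (3S,4R,5S)-3-{(R)-[4-(benzyloxy)-3-methoxyphenyl](hydroxy)methyl}-5-(3,4-dimethoxyphenyl)-4-(hydroxymethyl)oxolan-3-ol | COc1cc([C@@H](O)[C@@]2(O)CO[C@H](c3ccc(OC)c(OC)c3)[C@H]2CO)ccc1OCc1ccccc1 | intermediate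
19 | [(2S,3R,4S)-4-{(R)-[4-(benzyloxy)-3-methoxyphenyl](hydroxy)methyl}-2-(3,4-dimethoxyphenyl)-4-hydroxyoxolan-3-yl]methyl 4-methylbenzenesulfonate | COc1cc([C@@H](O)[C@@]2(O)CO[C@H](c3ccc(OC)c(OC)c3)[C@H]2COS(=O)(=O)c4ccc(C)cc4)ccc1OCc1ccccc1 | intermediate
20 | (1S,2R,5R,6S)-2-[4-(benzyloxy)-3-methoxyphenyl]-6-(3,4-dimethoxyphenyl)-3,7-dioxabicyclo[3.3.0]octan-1-ol | COc1cc([C@H]2OC[C@@H]3[C@@H](c4ccc(OC)c(OC)c4)OC[C@]23O)ccc1OCc1ccccc1 | intermediate
21 | (1S,2R,5R,6S)-2-[4-(benzyloxy)-3-methoxyphenyl]-6-(3,4-dimethoxyphenyl)-3,7-dioxabicyclo[3.3.0]octan-1-yl acetate | COc1cc([C@H]2OC[C@@H]3[C@@H](c4ccc(OC)c(OC)c4)OC[C@]23OC(C)=O)ccc1OCc1ccccc1 | intermediate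
22 | (1S,2R,5R,6S)-6-(3,4-dimethoxyphenyl)-2-(4-hydroxy-3-methoxyphenyl)-3,7-dioxabicyclo[3.3.0]octan-1-yl acetate | COc1cc([C@H]2OC[C@@H]3[C@@H](c4ccc(OC)c(OC)c4)OC[C@]23OC(C)=O)ccc1O | target

## Step count and least certain steps

Total step count: 14. Longest linear sequence: 14 steps (1 or 2 to 22; 4 and 7 enter at steps 2 and 3).

**Step 10 (key step).** The most likely failure is transfer of the silyl group from O4 to the C6 alkoxide ahead of ring closure, after which the C4 alkoxide closes the isomeric oxolane at C8. Direct 5-endo attack of the C6 alkoxide at C2 is the second risk if the Payne isomerisation is slow against the crowded C1. The fallback sets out from 14 and returns at 17; it keeps O6 silylated while the Payne isomer is trapped by an external nucleophile. PhSH, aq. NaOH and t-BuOH at 60 °C should give the C8 phenyl sulfide F1 (Payne rearrangement with thiolate capture at the terminal carbon, C1 inverted as in the cascade). Bu4NF/AcOH then frees the C6 hydroxyl to give the alcohol F2. S-Methylation with Me3OBF4 in CH2Cl2 gives the sulfonium tetrafluoroborate F3, and K2CO3 in MeCN lets the C6 oxygen displace methyl phenyl sulfide at C8, directly or through 16, which gives 17.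

**Step 8.** The most likely failure is opening of the new epoxide at benzylic C2 by isopropanol, hydroperoxide or tartrate on the Lewis-acidic titanium centre, helped by the para-benzyloxy group; slow turnover caused by the branched C1 substituent would make this worse. The fallback goes from 13 to 14 by metal-free epoxidation with the dioxirane formed from the D-fructose-derived Shi ketone (1,2:4,5-di-O-isopropylidene-β-D-erythro-2,3-hexodiulo-2,6-pyranose, KHSO5 as its triple salt, K2CO3 buffer near pH 10, Bu4NHSO4, MeCN–dimethoxymethane–water, 0 °C). This ketone gives the (2R,3R) series from (E)-3-aryl allylic alcohols and the medium is basic, so the epoxide never meets a Lewis acid. No new compound is made.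

**Step 9.** The most likely failure is loss of the primary tri-isopropylsilyl ether together with the triethylsilyl ether, or attack of the freed C6 hydroxyl on C2 of the epoxide during isolation. The fallback goes from 13 to 15 with the order reversed. The triethylsilyl ether is removed before the epoxide exists (pyridinium p-toluenesulfonate, MeOH, 0 °C), which gives the diol F4. F4 is then epoxidised under the titanium-free, buffered dioxirane conditions named for step 8, which tolerate free hydroxyls, and gives 15 directly.

**Step 12.** The most likely failure is sulfonylation at the benzylic C2 hydroxyl followed by ionisation and loss of configuration at C2, or closure by the C1 oxygen to an oxetane. The fallback goes from 18 to 20 by Mitsunobu cyclodehydration (PPh3, diisopropyl azodicarboxylate, THF, 0 °C to rt). The phosphonium activates the least hindered, primary hydroxyl and the C2 hydroxyl displaces it, so neither a sulfonate nor a base is involved. No new compound is made.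

## Further compounds

F1 | step 10 | C8 phenyl sulfide with C1 and C2 hydroxyls from 14 (C6 triethylsilyl ether, C4 tri-isopropylsilyl ether; C1, C2, C5, C6 as in 17) | COc1cc([C@@H](O)[C@@](O)(CSc2ccccc2)[C@H](CO[Si](C(C)C)(C(C)C)C(C)C)[C@H](O[Si](CC)(CC)CC)c3ccc(OC)c(OC)c3)ccc1OCc1ccccc1
F2 | step 10 | C6 alcohol of F1 (triethylsilyl group removed) | COc1cc([C@@H](O)[C@@](O)(CSc2ccccc2)[C@H](CO[Si](C(C)C)(C(C)C)C(C)C)[C@H](O)c3ccc(OC)c(OC)c3)ccc1OCc1ccccc1
F3 | step 10 | S-methyl S-phenyl sulfonium tetrafluoroborate of F2 | COc1cc([C@@H](O)[C@@](O)(C[S+](C)c2ccccc2)[C@H](CO[Si](C(C)C)(C(C)C)C(C)C)[C@H](O)c3ccc(OC)c(OC)c3)ccc1OCc1ccccc1.F[B-](F)(F)F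
F0 | step 8 | none | none
F4 | step 9 | (2E,3R,4S)-2-[4-(benzyloxy)-3-methoxybenzylidene]-4-(3,4-dimethoxyphenyl)-3-{[(triisopropylsilyl)oxy]methyl}butane-1,4-diol | CC(C)[Si](OC[C@@H](/C(CO)=C\c1ccc(OCc2ccccc2)c(OC)c1)[C@H](O)c1ccc(OC)c(OC)c1)(C(C)C)C(C)C
F0 | step 12 | none | none
A1 | alternative 1 | (1Z)-1-[4-(tert-butyldimethylsilyloxy)-3-methoxyphenyl]-3-{(R)-(3,4-dimethoxyphenyl)[(2R)-oxiran-2-yl]methoxy}prop-1-en-2-yl acetate | COc1ccc([C@@H](OC/C(OC(C)=O)=C/c2ccc(O[Si](C)(C)C(C)(C)C)c(OC)c2)[C@H]3CO3)cc1OC
A2 | alternative 1 | (1S,2R,5R,6S)-2-[4-(tert-butyldimethylsilyloxy)-3-methoxyphenyl]-6-(3,4-dimethoxyphenyl)-3,7-dioxabicyclo[3.3.0]octan-1-yl acetate | COc1cc([C@H]2OC[C@@H]3[C@@H](c4ccc(OC)c(OC)c4)OC[C@]23OC(C)=O)ccc1O[Si](C)(C)C(C)(C)C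
A3 | alternative 2 | 1-(benzyloxy)-4-{chloro[(trimethylsilyl)methoxy]methyl}-2-methoxybenzene (racemic) | COc1cc(C(Cl)OC[Si](C)(C)C)ccc1OCc1ccccc1
A4 | alternative 2 | carbonyl ylide from A3 (4-benzyloxy-3-methoxybenzylidene oxonium methylide) | COc1cc(C=[O+][CH2-])ccc1OCc1ccccc1
A5 | alternative 2 | (5S)-5-(3,4-dimethoxyphenyl)-2-oxo-2,5-dihydrofuran-3-yl acetate | CC(=O)OC1=C[C@@H](c2ccc(OC)c(OC)c2)OC1=O
A6 | alternative 2 | (1R,2R,5R,6S)-2-[4-(benzyloxy)-3-methoxyphenyl]-6-(3,4-dimethoxyphenyl)-8-oxo-3,7-dioxabicyclo[3.3.0]octan-1-yl acetate | COc1cc([C@H]2OC[C@@H]3[C@@H](c4ccc(OC)c(OC)c4)OC(=O)[C@]23OC(C)=O)ccc1OCc1ccccc1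
A7 | alternative 3 | (4R,5S)-4-({[4-(benzyloxy)-3-methoxybenzyl]oxy}methyl)-5-(3,4-dimethoxyphenyl)oxolan-3-one | COc1cc(COC[C@H]2C(=O)CO[C@@H]2c3ccc(OC)c(OC)c3)ccc1OCc1ccccc1
A8 | alternative 3 | (1S,2R,5R,6S)-2-[4-(benzyloxy)-3-methoxyphenyl]-6-(3,4-dimethoxyphenyl)-3,7-dioxabicyclo[3.3.0]octan-1-ol (identical with 20) | COc1cc([C@H]2OC[C@@H]3[C@@H](c4ccc(OC)c(OC)c4)OC[C@]23O)ccc1OCc1ccccc1
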